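The ratio I want from this flask is X used up over X still free at the end of the run.

X 0.10 M; Z 5.00 equiv; time 4.0 h

    X.Q ⇌ L + J (K1 = 0.053 M, k1 = 0.0027 s⁻¹)
    D ⇌ J, rate k2*(cs2 - [J]) while solid is left; crystals form when [J] > cs2 (cs2 = 7.8 mM, k2 = 0.033 s⁻¹)
    X + Q ⇌ X.Q (K3 = 13 M⁻¹, k3 = 0.18 M⁻¹ s⁻¹)
    Z ⇌ Q, rate k4*(cs4 - [Q]) while solid is left; crystals form when [Q] > cs4 (cs4 = 0.058 M, k4 = 0.020 s⁻¹)

1. share of the X used up at 4.0 h
2. L at 4.0 h, in percent of the X charged
3. X.Q at 4.0 h, in percent of the X charged

- amounts and yields of J count D too
- given per volume of solution although it is solid: D, Z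
- at the start none of Z is in solution
- run time (flask): 4.0 h

Does solid Z last? The flask can take up at most one Q per X plus a solution saturated at 0.058 M, and the charge is 3.16 times that, so solid stays. Z dissolves with a half-life of 0.578 min, short against 4.0 h, so I take Q at 0.058 M at the end, which makes the binding of X pseudo-first-order. Full turnover would offer 12.8 times the solubility of J, so I expect crystals of D, and I assume they keep J near 7.8 mM.

What do these two levels give at balance? X.Q over X is 0.754, and L over X.Q is 6.79. The turnover ratio, X used up over X still free, is the first times one plus the second: 5.88. I reckon 85.5% of X used up, 74.4% as L and 11.0% as X.Q.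

Is there time? X and X.Q exchange faster than X.Q goes on to L, so I put the slow half-life at 7.41 min. The run is 32.4 of these, so I commit to the balance.

The forecast gives 85.5% used up (82% to 88%), 74.5% of L (70% to 78%) and 11% of X.Q (9.5% to 12.5%), “assuming D crystallises readily once J exceeds its solubility”.

The simulation gives 85.5% used up, 74.5% of L and 11.0% of X.Q. In this flask the half-lives at the end, 1.1 min for X binding Q and 1.68 min for the exchange of X.Q with L and J, are short against 4.0 h, and the turnover ratio read from the conversion is 5.90, close to my 5.88. The neighbour flask with 1.20 equiv of Z ends with solid Z at 0% of its charge, Q at 0.0398 M and J at 0.00780 M. With J at the same level, I scale my turnover ratio by the two levels of Q and get 4.04 for the neighbour flask, which means 80.2% of X used up, and that flask stands at 80.2%.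

(All constants were drawn at random within sensible limits; the flask was simulated.)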